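The vessel is closed and stirred, so I keep a ledger of the electrophile.

    electrophile + nucleophile → acid set free + target (k1 = 0.895 L mol⁻¹ h⁻¹)
    nucleophile + acid set free ⇌ protonated nucleophile, settled at all times (K2 = 3440 L mol⁻¹)
    acid set free + free base ⇌ salt of the base (K3 = 3470 L mol⁻¹, k3 = 17.9 L mol⁻¹ h⁻¹)
    nucleophile ⇌ dormant form (K4 = 2.01, k4 = 0.269 h⁻¹)
    acid set free + target → side product A (k5 = 0.816 L mol⁻¹ h⁻¹)
    electrophile + target → side product B (k6 = 2.66 L mol⁻¹ h⁻¹)

electrophile 36 mM; nucleophile 32.4 mM; free base 72.0 mM; time 10 d

1. part of the electrophile that has reacted at 10 d
2. share of free nucleophile in free nucleophile and protonated nucleophile together, at 10 d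

Each nucleophile that reacts takes one electrophile and gives one target and one acid set free. The target then takes electrophile with constant 2.66 L mol⁻¹ h⁻¹ against 0.895 L mol⁻¹ h⁻¹ for the nucleophile, so I book it as side product B, at two electrophiles per nucleophile. I leave side product A empty. I carry the reach 180%, the electrophile that the charged nucleophile can consume at two apiece, in percent of the electrophile charged. It exceeds the charge, so the electrophile is the limiting reagent, and the books close with 14.4 mM of nucleophile over.

For the pace, I take free nucleophile as 33.2% of what remains, against the dormant form, and ignore protonation. Integrating gives an exponent of 2.06 and 6.13% of the electrophile left, so c is 93.9%. The acid, about half the electrophile charged, sits on the free base. Since K2 and K3 nearly match, base over salt gives fr as 75.2%.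

The forecast gives 92.5% and 76.2%, holding that “the target stays low because it is quickly consumed by the electrophile”. Its c stands below mine.

The flask gives 91.7% and 75.5%. At 10.0 d, side product B holds 87.0% of the electrophile charged. Left until 100 d, this flask reaches 100%, and free nucleophile, protonated nucleophile and dormant form together stand at 13.6 mM, against the 14.4 mM the reach left over.

A neighbour charged with 140 mM of electrophile, all else held, has a reach of 46.3%, which puts the nucleophile short. Its computed c is 45.7%, with free nucleophile down to 0.28% of its charge.

The constants used here come from no measurement; no experiment stands behind them.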